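Slowness was what I looked at in the east flask: it read 0% target at 10.0 h, and the west run, with 1 mM of protic impurity against 2 mM, still read 0% at 8.00 h.

| flask | substrate | partner | protic impurity | remark | time |
|---|---|---|---|---|---|
| east | 20 mM | 10 mM | 2 mM | the very flask that is asked about, followed so far |  |
| west | 20 mM | 10 mM | 1 mM | run made earlier |  |
| flask | 20 mM | 10.0 mM | 2.00 mM |  | 8.0 d |

| run | time / h | target / % |
|---|---|---|
| east | 10.0 | 0 |
| east | 20.0 | 14 |
| east | 50.0 | 39 |
| east | 120 | 39 |
| west | 2.00 | 0 |
| west | 4.00 | 0 |
| west | 5.00 | 0 |
| west | 8.00 | 0 |

(readings scatter by 1.5 percentage points)

- removed target is counted in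
- additions bring no volume worth counting

- gamma: at 8.0 d add substrate, 50.0% of the amount charged, then wait 8.0 d
- alpha: at 8.0 d add partner, 100% of the amount charged, then wait 8.0 d
- delta: at 8.0 d take out 90% of the target then present, then wait 8.0 d
- beta: change nothing and wait 8.0 d more

* target, in percent of the substrate first charged, at 8.0 d
* the remedy with the largest gain of target, or "none" below 2 percentage points (gamma / alpha / delta / beta / none)
* target present, with what was taken out counted in, in percent of the substrate first charged, after alpha
* target present, with what was taken out counted in, in percent of the substrate first charged, after beta

I asked whether the east flask was still slow or had stopped. It read 39% at 50.0 h and 39% at 120 h, a change of 0 percentage points against a scatter of 1.5 points, so I took it as stopped, with about 12.2 mM of substrate unconverted by that reading.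

So what had stopped the east flask? Partner is the limiting reagent, 10.0 mM against 20 mM of substrate, and one to one it allows 50.0%. The reading of 7.80 mM target falls 2.20 mM short of the partner charge, close to the 2.00 mM of protic impurity. I therefore reckoned with a ceiling, usable partner over substrate charged, that is c(partner) minus c(protic impurity), over c(substrate): 40.0%. The last reading lies 1 point under it.

Which remedy raises the ceiling? Gamma, delta and beta leave usable partner unchanged, so I expected no gain from them. Alpha, with the protic impurity taken as consumed, lifts the ceiling to 90.0%. The east readings rose by 25 points between 20.0 h and 50.0 h. Alpha needs twice that, and 8.0 d is 6.40 times that span, so I committed to the full ceiling.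

The forecast gave 39.5% now, 39.5% after beta and 89% after alpha, which is a little under my 90.0% for alpha, and it chose alpha. In its words: “The lag before product forms fits the impurity being scavenged first”.

The flask gave 40.0% at 8.0 d, 40.0% after beta and 90.0% after alpha, so alpha was best, with a gain of 50 points. At 192 h it held 2.00 mM of quenched reagent, with partner at 0% of its charge. Read as the fraction left, the ceiling gives 60.0% of the substrate, and the flask had 60.0% free at 192 h.

    substrate + partner + target → 2 target (k = 2400 /M²/h)
    substrate + partner → target (k = 0.00460 /M/h)
    partner + protic impurity → quenched reagent (k = 58.0 /M/h)

For the neighbour charged with 17 mM of partner, the ceiling reckons to 75.0%, leaving 25.0% of the substrate. The computed neighbour gave 75.0% target and 25.0% substrate at 192 h.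

The readings stem from a simulated flask with made-up constants, noise included.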